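The cyclopentane (C2 bearing isopropenyl, C3, C4, carbinol C5, C6 bearing chain carbon C7) is cut at C4–C5, because the tertiary carbinol C5 sits beside the unsubstituted methylene C4. A samarium diiodide Barbier cyclization of an acyclic δ-iodo methyl ketone then makes this bond, the ring and the C5 stereocentre at once, the C7 benzyl ether β to the ketone steering the addition by chelation. The precursor is (3S,4S)-3-(benzyloxymethyl)-4-(2-iodoethyl)-5-methylhex-5-en-2-one, whose two stereocentres come from an asymmetric conjugate addition to 5,6-dihydro-2H-pyran-2-one and a trans-selective lactone alkylation. After ring closure, C7 becomes an aldehyde that is joined to a separately built C30 polyenyl phosphonium salt.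

Key step: step 6

Remarks on the chemistry
- Numbering: carotenoid numbering is used for the target (C1 isopropenyl carbon, ring C2–C6, chain from C7, primed numbers for the acyclic half). The target is (2S,5S,6R), all-E; on the ring, isopropenyl and C7 are trans, hydroxyl and C7 cis.
- Assumption: (S)-BINAP on rhodium is taken to expose the same enoate face of 1 as it does in other cyclic enones and enoates, which gives the S centre in 3. If the sense proved opposite, (R)-BINAP would be used with no other change.
- Assumption: geranyl bromide 14 and crocetindialdehyde 16 are purchased. All polyenes are handled under argon in the dark.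
- Design of the precursor: the benzyl ether on C7 is kept on purpose, because a small, Lewis-basic ether oxygen is needed for the samarium chelate (a bulky silyl ether would not bind). HMPA is left out of the key step for the same reason.

Step 1
Reactants: 1 5,6-dihydro-2H-pyran-2-one; 2 potassium isopropenyltrifluoroborate
Product: 3 (S)-4-(prop-1-en-2-yl)tetrahydro-2H-pyran-2-one
Conditions: [Rh(OH)(cod)]2 (3 mol %), (S)-BINAP (7 mol %), premixed; 2 (2.5 equiv), 1,4-dioxane/H2O (10:1), 60 °C
Reagents that add atoms: none
Why: Rhodium-catalysed asymmetric 1,4-addition (Hayashi–Miyaura reaction), in which the trifluoroborate hydrolyses slowly to the boronic acid, the hydroxo rhodium–BINAP complex transmetalates it, the alkenylrhodium inserts the cis-enoate and water releases the product, the chiral ligand selecting the face that gives the S centre (C2 of the target).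

Step 2
Reactants: 3 (S)-4-(prop-1-en-2-yl)tetrahydro-2H-pyran-2-one; 4 benzyl chloromethyl ether
Product: 6 (3S,4S)-3-[(benzyloxy)methyl]-4-(prop-1-en-2-yl)tetrahydro-2H-pyran-2-one, via lithium lactone enolate 5 (not isolated)
Conditions: LiN(iPr)2, THF, −78 °C; then 4, −78 → −40 °C
Reagents that add atoms: none
Why: Kinetic enolate alkylation (SN2 on the α-chloro ether), in which the electrophile should enter the half-chair enolate anti to the neighbouring isopropenyl group and so set C6 of the target trans to C2.

Step 3
Reactants: 6 (3S,4S)-3-[(benzyloxy)methyl]-4-(prop-1-en-2-yl)tetrahydro-2H-pyran-2-one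
Product: 7 (2S,3S)-2-[(benzyloxy)methyl]-5-hydroxy-N-methoxy-N-methyl-3-(prop-1-en-2-yl)pentanamide
Conditions: MeNH(OMe)·HCl, AlMe3, CH2Cl2, 0 °C → rt; aq. KNaC4H4O6 work-up; crude used directly
Reagents that add atoms: N,O-dimethylhydroxylamine hydrochloride, CNOC.Cl
Why: Weinreb aminolysis of a lactone by the aluminium amide formed in situ, which attacks only the acyl carbon under non-basic conditions so that neither stereocentre is touched.

Step 4
Reactants: 7 (2S,3S)-2-[(benzyloxy)methyl]-5-hydroxy-N-methoxy-N-methyl-3-(prop-1-en-2-yl)pentanamide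
Product: 8 (2S,3S)-2-[(benzyloxy)methyl]-5-iodo-N-methoxy-N-methyl-3-(prop-1-en-2-yl)pentanamide
Conditions: I2, PPh3, imidazole, CH2Cl2, 0 °C
Reagents that add atoms: iodine, II
Why: Appel-type iodination, in which iodide displaces the primary alkoxyphosphonium group by SN2 faster than the hydroxy amide can close back to the lactone, with no stereocentre involved.

Step 5
Reactants: 8 (2S,3S)-2-[(benzyloxy)methyl]-5-iodo-N-methoxy-N-methyl-3-(prop-1-en-2-yl)pentanamide
Product: 9 (3S,4S)-3-[(benzyloxy)methyl]-4-(2-iodoethyl)-5-methylhex-5-en-2-one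
Conditions: MeMgBr, THF, −20 → 0 °C; cold pH 7 buffer quench
Reagents that add atoms: methylmagnesium bromide, C[Mg]Br
Why: Weinreb ketone synthesis, in which the magnesium-chelated tetrahedral adduct resists a second addition and enolisation, the primary iodide is inert to the Grignard reagent at this temperature, and the neutral quench should keep the α-centre C6 and the β-benzyloxy group intact.

Step 6
Reactants: 9 (3S,4S)-3-[(benzyloxy)methyl]-4-(2-iodoethyl)-5-methylhex-5-en-2-one
Product: 11 (1S,2S,3S)-2-[(benzyloxy)methyl]-1-methyl-3-(prop-1-en-2-yl)cyclopentan-1-ol, via alkylsamarium diiodide 10 (not isolated)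
Conditions: SmI2 (2.5 equiv), Fe(dbm)3 [tris(dibenzoylmethanato)iron] (2 mol %), THF, −78 → 0 °C, no HMPA; aq. NaHCO3
Reagents that add atoms: none
Why: SmI2 passes two electrons in succession into the C4–I bond of 9, giving the primary radical and then alkylsamarium 10, whose C4 adds to the C5 carbonyl, so that one operation forms the C4–C5 bond, the cyclopentane and the tertiary alcohol (a ketyl-first sequence would lead to the same alkoxide). The closest known reaction type is the samarium diiodide intramolecular Barbier cyclisation of ω-iodoalkyl ketones, including variants directed by chelation to a β-oxygen donor. The ring closes in the 5-exo-trig mode on the C=O group, leaving the oxygen exocyclic. The new centre C5 is set by chelation: the samarium ion, trivalent at this stage, is held between the carbonyl oxygen and the ether oxygen on C7 in a six-membered chelate ring, which keeps the C=O bond syn to C7 while C4 swings in from the C2 side, so the hydroxyl should end cis to C7 and the methyl trans (1S in 11). The step needs chemoselectivity for iodide reduction over ketyl coupling and over radical addition to the alkene, which the substrate secures because the iodide is primary and easily reduced and because the only closures of the C4 radical onto the isopropenyl group would be 4-exo or 5-endo, both far slower than the second electron transfer. It also needs the chelate to survive and C6 to keep its configuration, hence HMPA is omitted in favour of a trivalent iron catalyst and the medium stays cold and non-basic, the C2/C6 relationship being already fixed in 9.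

Step 7
Reactants: 11 (1S,2S,3S)-2-[(benzyloxy)methyl]-1-methyl-3-(prop-1-en-2-yl)cyclopentan-1-ol
Product: 12 (1S,2S,3S)-2-(hydroxymethyl)-1-methyl-3-(prop-1-en-2-yl)cyclopentan-1-ol
Conditions: LiC10H8 (lithium naphthalenide, excess), THF, −25 °C; H2O
Reagents that add atoms: none
Why: Reductive debenzylation by electron transfer from the arene radical anion into the benzyl ether, which cleaves the benzylic C–O bond while the isolated 1,1-disubstituted alkene, the tertiary alkoxide and all stereocentres stay untouched.

Step 8
Reactants: 12 (1S,2S,3S)-2-(hydroxymethyl)-1-methyl-3-(prop-1-en-2-yl)cyclopentan-1-ol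
Product: 13 (1R,2S,5S)-2-hydroxy-2-methyl-5-(prop-1-en-2-yl)cyclopentane-1-carbaldehyde
Conditions: TEMPO (10 mol %), PhI(OAc)2, CH2Cl2, rt; crude used at once
Reagents that add atoms: none
Why: Oxoammonium-mediated (TEMPO) oxidation, in which only the primary carbinol can be oxidised, the nearly neutral medium should spare the β-hydroxy aldehyde from dehydration and retro-aldol cleavage, and C6 already holds its more stable arrangement trans to the isopropenyl group.

Step 9
Reactants: 14 geranyl bromide [(2E)-1-bromo-3,7-dimethylocta-2,6-diene]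
Product: 15 diethyl [(2E)-3,7-dimethylocta-2,6-dien-1-yl]phosphonate
Conditions: P(OEt)3, neat, 130 °C, EtBr distilled off
Reagents that add atoms: triethyl phosphite, CCOP(OCC)OCC
Why: Michaelis–Arbuzov reaction, in which phosphorus attacks the primary allylic bromide by SN2 and bromide dealkylates the phosphonium intermediate, leaving the E double bond untouched.

Step 10
Reactants: 15 diethyl [(2E)-3,7-dimethylocta-2,6-dien-1-yl]phosphonate; 16 crocetindialdehyde [(2E,4E,6E,8E,10E,12E,14E)-2,6,11,15-tetramethylhexadeca-2,4,6,8,10,12,14-heptaenedial]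
Product: 18 apo-8'-lycopenal [(2E,4E,6E,8E,10E,12E,14E,16E,18E)-2,6,11,15,19,23-hexamethyltetracosa-2,4,6,8,10,12,14,16,18,22-decaenal], via potassium phosphonate carbanion 17 (not isolated)
Conditions: KN(SiMe3)2, THF, −78 °C; then added slowly to 16 (2.5 equiv), THF, −40 → 0 °C, dark, argon; excess 16 recovered
Reagents that add atoms: none
Why: Horner–Wadsworth–Emmons olefination with an allylic phosphonate carbanion, which should give the new C7'=C8' bond in the E form, while the excess of dialdehyde and the lower electrophilicity of the product aldehyde (longer polyene, no second formyl acceptor) should hold the reaction at mono-olefination.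

Step 11
Reactants: 18 apo-8'-lycopenal
Product: 19 (2E,4E,6E,8E,10E,12E,14E,16E,18E)-2,6,11,15,19,23-hexamethyltetracosa-2,4,6,8,10,12,14,16,18,22-decaen-1-ol
Conditions: NaBH4, EtOH/THF, 0 °C, dark
Reagents that add atoms: none
Why: Hydride 1,2-reduction of the conjugated aldehyde, the only reducible group present, so the polyene geometry is retained.

Step 12
Reactants: 19 (2E,4E,6E,8E,10E,12E,14E,16E,18E)-2,6,11,15,19,23-hexamethyltetracosa-2,4,6,8,10,12,14,16,18,22-decaen-1-ol
Product: 20 [(2E,4E,6E,8E,10E,12E,14E,16E,18E)-2,6,11,15,19,23-hexamethyltetracosa-2,4,6,8,10,12,14,16,18,22-decaen-1-yl]triphenylphosphonium bromide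
Conditions: PPh3·HBr, MeOH/CH2Cl2, rt, dark, argon
Reagents that add atoms: triphenylphosphine hydrobromide, Br.c1ccc(cc1)P(c1ccccc1)c1ccccc1
Why: Acid-assisted substitution of a polyenylic alcohol (the standard preparation of carotenoid Wittig salts), in which the delocalised cation is trapped by PPh3 at the terminal carbon, the position that keeps the whole polyene conjugated, while the weakly acidic reagent leaves the isolated trisubstituted alkene alone.

Step 13
Reactants: 13 (1R,2S,5S)-2-hydroxy-2-methyl-5-(prop-1-en-2-yl)cyclopentane-1-carbaldehyde; 20 C30 polyenyl triphenylphosphonium bromide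
Product: 22 target CNP0222499.1, (1S,2R,3S)-1-methyl-2-[(1E,3E,5E,7E,9E,11E,13E,15E,17E,19E)-3,7,12,16,20,24-hexamethylpentacosa-1,3,5,7,9,11,13,15,17,19,23-undecaen-1-yl]-3-(prop-1-en-2-yl)cyclopentan-1-ol, via polyenylidene phosphorane 21 (not isolated)
Conditions: 1,2-epoxybutane/EtOH, 60 °C, dark, argon; then I2 (cat.), n-hexane, rt, diffuse light if a 7Z isomer is present; crystallisation
Reagents that add atoms: none
Why: Wittig olefination under base-free conditions, in which bromide opens the epoxide to an alkoxide that generates the delocalised ylide in low concentration, so the β-hydroxy aldehyde never meets a strong base, and such a highly conjugated (stabilised) ylide should give the E C7=C8 bond without disturbing C2, C5 or C6.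

Compound list
1 | 5,6-dihydro-2H-pyran-2-one | O=C1C=CCCO1 | starting material
2 | potassium isopropenyltrifluoroborate | C=C(C)[B-](F)(F)F.[K+] | starting material
3 | (S)-4-(prop-1-en-2-yl)tetrahydro-2H-pyran-2-one | C=C(C)[C@H]1CCOC(=O)C1 | intermediate
4 | benzyl chloromethyl ether | ClCOCc1ccccc1 | starting material
5 | lithium enolate of 3 (formed in the flask) | C=C(C)[C@H]1CCOC([O-])=C1.[Li+] | intermediate
6 | (3S,4S)-3-[(benzyloxy)methyl]-4-(prop-1-en-2-yl)tetrahydro-2H-pyran-2-one | C=C(C)[C@H]1CCOC(=O)[C@@H]1COCc1ccccc1 | intermediate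
7 | (2S,3S)-2-[(benzyloxy)methyl]-5-hydroxy-N-methoxy-N-methyl-3-(prop-1-en-2-yl)pentanamide | C=C(C)[C@@H](CCO)[C@@H](COCc1ccccc1)C(=O)N(C)OC | intermediate
8 | (2S,3S)-2-[(benzyloxy)methyl]-5-iodo-N-methoxy-N-methyl-3-(prop-1-en-2-yl)pentanamide | C=C(C)[C@@H](CCI)[C@@H](COCc1ccccc1)C(=O)N(C)OC | intermediate
9 | (3S,4S)-3-[(benzyloxy)methyl]-4-(2-iodoethyl)-5-methylhex-5-en-2-one | C=C(C)[C@@H](CCI)[C@@H](COCc1ccccc1)C(C)=O | intermediate
10 | alkylsamarium diiodide from 9, samarium on C4 (formed in the flask) | C=C(C)[C@@H](CC[Sm](I)I)[C@@H](COCc1ccccc1)C(C)=O | intermediate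
11 | (1S,2S,3S)-2-[(benzyloxy)methyl]-1-methyl-3-(prop-1-en-2-yl)cyclopentan-1-ol | C=C(C)[C@H]1CC[C@](C)(O)[C@@H]1COCc1ccccc1 | intermediate
12 | (1S,2S,3S)-2-(hydroxymethyl)-1-methyl-3-(prop-1-en-2-yl)cyclopentan-1-ol | C=C(C)[C@H]1CC[C@](C)(O)[C@@H]1CO | intermediate
13 | (1R,2S,5S)-2-hydroxy-2-methyl-5-(prop-1-en-2-yl)cyclopentane-1-carbaldehyde | C=C(C)[C@H]1CC[C@](C)(O)[C@@H]1C=O | intermediate
14 | geranyl bromide, (2E)-1-bromo-3,7-dimethylocta-2,6-diene | CC(C)=CCC/C(C)=C/CBr | starting material
15 | diethyl [(2E)-3,7-dimethylocta-2,6-dien-1-yl]phosphonate | CC(C)=CCC/C(C)=C/CP(=O)(OCC)OCC | intermediate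
16 | crocetindialdehyde, (2E,4E,6E,8E,10E,12E,14E)-2,6,11,15-tetramethylhexadeca-2,4,6,8,10,12,14-heptaenedial | O=C/C(C)=C/C=C/C(C)=C/C=C/C=C(C)/C=C/C=C(C)/C=O | starting material
17 | potassium salt of the α-carbanion of 15 (formed in the flask) | CC(C)=CCC/C(C)=C/[CH-]P(=O)(OCC)OCC.[K+] | intermediate
18 | apo-8'-lycopenal, (2E,4E,6E,8E,10E,12E,14E,16E,18E)-2,6,11,15,19,23-hexamethyltetracosa-2,4,6,8,10,12,14,16,18,22-decaenal | CC(C)=CCC/C(C)=C/C=C/C(C)=C/C=C/C(C)=C/C=C/C=C(C)/C=C/C=C(C)/C=O | intermediate
19 | (2E,4E,6E,8E,10E,12E,14E,16E,18E)-2,6,11,15,19,23-hexamethyltetracosa-2,4,6,8,10,12,14,16,18,22-decaen-1-ol | CC(C)=CCC/C(C)=C/C=C/C(C)=C/C=C/C(C)=C/C=C/C=C(C)/C=C/C=C(C)/CO | intermediate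
20 | [(2E,4E,6E,8E,10E,12E,14E,16E,18E)-2,6,11,15,19,23-hexamethyltetracosa-2,4,6,8,10,12,14,16,18,22-decaen-1-yl]triphenylphosphonium bromide | CC(C)=CCC/C(C)=C/C=C/C(C)=C/C=C/C(C)=C/C=C/C=C(C)/C=C/C=C(C)/C[P+](c1ccccc1)(c1ccccc1)c1ccccc1.[Br-] | intermediate
21 | triphenylphosphonium ylide of 20 (formed in the flask) | CC(C)=CCC/C(C)=C/C=C/C(C)=C/C=C/C(C)=C/C=C/C=C(C)/C=C/C=C(C)/C=P(c1ccccc1)(c1ccccc1)c1ccccc1 | intermediate
22 | CNP0222499.1, (1S,2R,3S)-1-methyl-2-[(1E,3E,5E,7E,9E,11E,13E,15E,17E,19E)-3,7,12,16,20,24-hexamethylpentacosa-1,3,5,7,9,11,13,15,17,19,23-undecaen-1-yl]-3-(prop-1-en-2-yl)cyclopentan-1-ol | C=C(C)[C@H]1CC[C@](C)(O)[C@@H]1/C=C/C(C)=C/C=C/C(C)=C/C=C/C=C(C)/C=C/C=C(C)/C=C/C=C(\C)CCC=C(C)C | target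

Total step count: 13 (steps 1–8 ring fragment, steps 9–12 chain fragment, step 13 union).
Longest linear sequence: 9 steps (steps 1–8, then step 13).

Steps most likely to fail

Step 6. The ether oxygen may fail to hold the samarium, so that the hydroxyl is delivered trans to C7, or the ketone may be reduced or coupled before the iodide reacts. The fallback sets out from 8 and returns at 11. Treatment of 8 with t-BuLi (Et2O/pentane, −78 °C) should exchange iodine for lithium, and the alkyllithium should acylate itself on the Weinreb amide in a 5-exo closure to give (2S,3S)-2-[(benzyloxy)methyl]-3-(prop-1-en-2-yl)cyclopentan-1-one F1, in which the trans arrangement is also the thermodynamic one. Addition of MeMgBr in the presence of CeCl3 (THF, −78 °C) should then occur on the ring face opposite the neighbouring C6 substituent, which places the methyl trans and the hydroxyl cis to C7 and gives 11. The stereocentre is thus set by steric approach to a ring ketone and no longer by chelation in the ring closure.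

Step 13. The β-hydroxy aldehyde may open by retro-aldol cleavage or lose water while the ylide is generated, the stabilised ylide may add sluggishly to the hindered aldehyde, and E selectivity may be incomplete. The fallback sets out from 13 and returns at 22. Silylation of the tertiary hydroxyl with Et3SiOTf and 2,6-lutidine (CH2Cl2, −78 °C) should give (1R,2S,5S)-2-methyl-5-(prop-1-en-2-yl)-2-[(triethylsilyl)oxy]cyclopentane-1-carbaldehyde F2, which can no longer fragment. Ylide 21, preformed from 20 with NaN(SiMe3)2 in THF, should then give the triethylsilyl ether of the target F3, and Bu4NF in THF should release 22.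

Step 10. Both formyl groups may react, the allylic carbanion may attack through its γ-carbon or remove a proton from a methyl group of the polyenal, and the phosphonate adduct may be slow to eliminate. The fallback sets out from 14 and returns at 18. Geranyl bromide and PPh3 in toluene should give geranyltriphenylphosphonium bromide F4. Its far less basic ylide, generated slowly with NaOMe in MeOH/CH2Cl2 in the presence of excess 16, reacts only through the α-carbon and collapses irreversibly to the alkene. The resulting E/Z mixture at the new double bond would be equilibrated with catalytic I2 in light and the all-E aldehyde 18 crystallised.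

Further compounds
F1 | step 6 | (2S,3S)-2-[(benzyloxy)methyl]-3-(prop-1-en-2-yl)cyclopentan-1-one | C=C(C)[C@H]1CCC(=O)[C@@H]1COCc1ccccc1
F2 | step 13 | (1R,2S,5S)-2-methyl-5-(prop-1-en-2-yl)-2-[(triethylsilyl)oxy]cyclopentane-1-carbaldehyde | C=C(C)[C@H]1CC[C@](C)(O[Si](CC)(CC)CC)[C@@H]1C=O
F3 | step 13 | triethylsilyl ether of 22 at the C5 hydroxyl | C=C(C)[C@H]1CC[C@](C)(O[Si](CC)(CC)CC)[C@@H]1/C=C/C(C)=C/C=C/C(C)=C/C=C/C=C(C)/C=C/C=C(C)/C=C/C=C(\C)CCC=C(C)C
F4 | step 10 | geranyltriphenylphosphonium bromide, [(2E)-3,7-dimethylocta-2,6-dien-1-yl]triphenylphosphonium bromide | CC(C)=CCC/C(C)=C/C[P+](c1ccccc1)(c1ccccc1)c1ccccc1.[Br-]
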